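## Retrosynthetic overview
- Sophoraflavanone G (20) comes from the protected flavanone 19. The C ring is closed last, by asymmetric intramolecular oxa‑Michael addition of the 2'‑hydroxychalcone 18.
- 18 is disconnected by Claisen–Schmidt condensation into the lavandulylated acetophenone 15 and the 2,4‑bis(MOM)benzaldehyde 17. This is the late coupling of two fragments of comparable size.
- 15 comes from a Negishi coupling of (S)‑lavandulyl iodide (6) with the aryl iodide 11, followed by acetylation. 6 is made by Evans deconjugative alkylation of a senecioyl imide with prenyl bromide.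
- Both aromatic rings start from resorcinol. The A ring gets its third oxygen by Ir C–H borylation and oxidation. The B ring is formylated by Vilsmeier–Haack.

Assumptions:
- The target is (2S) at the flavanone C2 and (R) at the lavandulyl centre, as written in the SMILES.
- The lavandulyl centre is called (S) in 4, 5 and 6 and (R) from 12 onward. The spatial arrangement is unchanged; only the CIP priorities change when CO/CH2I becomes CH2Ar.
- (S)‑4‑benzyloxazolidin‑2‑one is a recoverable chiral auxiliary used as a reagent.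

## Route

**Step 1**
Reactants: 1, 3,3‑dimethylacryloyl chloride
Product: 2, (4S)‑4‑benzyl‑3‑(3‑methylbut‑2‑enoyl)oxazolidin‑2‑one
Conditions: (S)‑4‑benzyloxazolidin‑2‑one, n‑BuLi, THF, −78 → 0 °C
Reagents that add atoms: (S)‑4‑benzyloxazolidin‑2‑one, O=C1N[C@@H](Cc2ccccc2)CO1
Why: N‑acylation of the lithiated oxazolidinone gives the α,β‑unsaturated imide. The auxiliary carries the chirality for Step 2.

**Step 2**
Reactants: 2; 3, prenyl bromide (1‑bromo‑3‑methylbut‑2‑ene)
Product: 4, (4S)‑4‑benzyl‑3‑[(2S)‑5‑methyl‑2‑(prop‑1‑en‑2‑yl)hex‑4‑enoyl]oxazolidin‑2‑one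
Conditions: NaHMDS, THF, −78 °C, 1 h; then 3, −78 → −30 °C
Reagents that add atoms: none
Why: Evans deconjugative α‑alkylation. NaHMDS forms the Z, Na‑chelated dienolate, and the C4 benzyl group blocks one face. Prenyl bromide attacks the opposite face at Cα and sets the (S) centre.

**Step 3**
Reactants: 4
Product: 5, (2S)‑5‑methyl‑2‑(prop‑1‑en‑2‑yl)hex‑4‑en‑1‑ol ((S)‑lavandulol)
Conditions: LiBH4, H2O (1 equiv), Et2O, 0 °C
Reagents that add atoms: none
Why: Hydride cleaves the imide to the primary alcohol under near‑neutral conditions, so the α‑centre does not epimerise. The auxiliary is recovered.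

**Step 4**
Reactants: 5
Product: 6, (2S)‑1‑iodo‑5‑methyl‑2‑(prop‑1‑en‑2‑yl)hex‑4‑ene
Conditions: PPh3, imidazole, I2, CH2Cl2, 0 °C
Reagents that add atoms: iodine, II
Why: Appel‑type SN2 iodination at the primary carbon; the stereocentre is not involved.

**Step 5**
Reactants: 7, resorcinol
Product: 8, 1,3‑bis(methoxymethoxy)benzene
Conditions: MOMCl, i‑Pr2NEt, CH2Cl2, 0 °C → rt
Reagents that add atoms: MOMCl, COCCl
Why: Standard O‑alkylation gives the MOM ethers, which later direct lithiation.

**Step 6**
Reactants: 8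
Product: 9, 3,5‑bis(methoxymethoxy)phenol
Conditions: [Ir(cod)OMe]2 (1.5 mol%), dtbpy (3 mol%), B2pin2 (0.55 equiv), THF, 80 °C; then 30% H2O2, 2 M NaOH, 0 °C → rt (one pot)
Reagents that add atoms: hydrogen peroxide, OO (supplies the phenol oxygen; the Bpin group is only an intermediate)
Why: Sterically controlled Ir‑catalysed C–H borylation occurs at C5, meta to both OMOM groups. Oxidative deboronation then gives the phenol, which completes the 1,3,5‑trioxygenated A‑ring pattern.

**Step 7**
Reactants: 9
Product: 10, 1,3,5‑tris(methoxymethoxy)benzene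
Conditions: MOMCl, i‑Pr2NEt, CH2Cl2, 0 °C → rt
Reagents that add atoms: MOMCl, COCCl
Why: O‑alkylation of the phenol gives a symmetric arene. All three ring C–H positions are equivalent and flanked by two OMOM groups.

**Step 8**
Reactants: 10
Product: 11, 2‑iodo‑1,3,5‑tris(methoxymethoxy)benzene
Conditions: n‑BuLi, THF, 0 °C; then I2, −78 °C → rt
Reagents that add atoms: iodine, II
Why: Directed ortho‑metalation between two OMOM groups, followed by iodine quench, gives the aryl iodide.

**Step 9**
Reactants: 6; 11
Product: 12, 2‑[(2R)‑5‑methyl‑2‑(prop‑1‑en‑2‑yl)hex‑4‑en‑1‑yl]‑1,3,5‑tris(methoxymethoxy)benzene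
Conditions: (a) 6, Zn dust, LiCl, TMSCl/BrCH2CH2Br (cat.), THF, 40 °C; (b) 11, Pd‑PEPPSI‑IPent (3 mol%), THF/toluene, 60 °C
Reagents that add atoms: none
Why: Negishi coupling of a primary alkylzinc with a hindered aryl iodide. The stereocentre is β to the C–Zn bond and is retained, and the bulky NHC ligand favours reductive elimination over β‑hydride elimination.

**Step 10**
Reactants: 12
Product: 13, 1‑{3‑[(2R)‑lavandulyl]‑2,4,6‑tris(methoxymethoxy)phenyl}ethan‑1‑one
Conditions: n‑BuLi, TMEDA, THF, −20 → 0 °C; then CH3C(O)N(OMe)Me, −78 °C → rt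
Reagents that add atoms: N‑methoxy‑N‑methylacetamide, CC(=O)N(C)OC
Why: Directed ortho‑lithiation at the only two (equivalent) ring C–H positions, then acylation with a Weinreb amide, which stops cleanly at the methyl ketone.

**Step 11**
Reactants: 13
Product: 14, 1‑{3‑[(2R)‑lavandulyl]‑2,4,6‑trihydroxyphenyl}ethan‑1‑one
Conditions: ZnBr2 (6 equiv), n‑PrSH (10 equiv), CH2Cl2, 0 °C → rt
Reagents that add atoms: none
Why: Lewis‑acid/thiol cleavage of the aryl MOM acetals is non‑protic. The thiol also scavenges the released formaldehyde, so the phloroglucinol ring is not hydroxymethylated and the alkenes survive.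

**Step 12**
Reactants: 14
Product: 15, 1‑{2‑hydroxy‑3‑[(2R)‑lavandulyl]‑4,6‑bis(methoxymethoxy)phenyl}ethan‑1‑one
Conditions: MOMCl (2.1 equiv), i‑Pr2NEt (2.5 equiv), CH2Cl2, 0 °C
Reagents that add atoms: MOMCl, COCCl
Why: The acidic 4'‑OH reacts first, then the unhindered 6'‑OH. The 2'‑OH is flanked by the lavandulyl group and chelated to the carbonyl, so it stays free. This places the free OH next to the lavandulyl carbon, as needed for the 8‑lavandulyl ring closure.

**Step 13**
Reactants: 7, resorcinol
Product: 16, 2,4‑dihydroxybenzaldehyde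
Conditions: POCl3, DMF, MeCN, 0 °C → rt; then H2O
Reagents that add atoms: DMF, CN(C)C=O (supplies the CHO carbon)
Why: Vilsmeier–Haack formylation occurs at C4, para to one OH and ortho to the other.

**Step 14**
Reactants: 16
Product: 17, 2,4‑bis(methoxymethoxy)benzaldehyde
Conditions: MOMCl, i‑Pr2NEt, CH2Cl2, 0 °C → rt
Reagents that add atoms: MOMCl, COCCl
Why: O‑alkylation masks both phenols so they survive the basic condensation in Step 15.

**Step 15**
Reactants: 15; 17
Product: 18, (E)‑1‑{2‑hydroxy‑3‑[(2R)‑lavandulyl]‑4,6‑bis(methoxymethoxy)phenyl}‑3‑[2,4‑bis(methoxymethoxy)phenyl]prop‑2‑en‑1‑one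
Conditions: KOH, EtOH/H2O, 0 °C → rt, 48 h; then aq. NH4Cl
Reagents that add atoms: none
Why: Claisen–Schmidt aldol condensation gives the thermodynamic E‑enone. In base the 2'‑phenolate is stable, which prevents premature unselective cyclisation. This is the late fragment coupling.

**Step 16**
Reactants: 18
Product: 19, (2S)‑2‑[2,4‑bis(methoxymethoxy)phenyl]‑5,7‑bis(methoxymethoxy)‑8‑[(2R)‑lavandulyl]chroman‑4‑one
Conditions: quinidine‑ or quinine‑derived bifunctional thiourea (20 mol%; the pseudoenantiomer that delivers the (2S) flavanone, chosen by trial), toluene, 25 °C, 4 d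
Reagents that add atoms: none
Why: Asymmetric 6‑endo intramolecular oxa‑Michael addition. The tertiary amine organises the 2'‑phenol and the thiourea H‑bonds the enone carbonyl, so oxygen is delivered to one enone face and sets C2 as (S).

**Step 17**
Reactants: 19
Product: 20, sophoraflavanone G
Conditions: ZnBr2 (8 equiv), n‑PrSH (12 equiv), CH2Cl2, 0 °C → rt
Reagents that add atoms: none
Why: The same mild, non‑reductive, non‑basic MOM cleavage removes all four MOM groups. The alkenes are untouched, and neither stereocentre is involved (no base, so no retro‑oxa‑Michael epimerisation at C2).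

## Compound list
1 | 3,3‑dimethylacryloyl chloride | CC(C)=CC(=O)Cl | starting material
2 | (4S)‑4‑benzyl‑3‑(3‑methylbut‑2‑enoyl)oxazolidin‑2‑one | CC(C)=CC(=O)N1[C@@H](Cc2ccccc2)COC1=O | intermediate
3 | prenyl bromide | CC(C)=CCBr | starting material
4 | (4S)‑4‑benzyl‑3‑[(2S)‑5‑methyl‑2‑(prop‑1‑en‑2‑yl)hex‑4‑enoyl]oxazolidin‑2‑one | C=C(C)[C@H](CC=C(C)C)C(=O)N1[C@@H](Cc2ccccc2)COC1=O | intermediate
5 | (2S)‑5‑methyl‑2‑(prop‑1‑en‑2‑yl)hex‑4‑en‑1‑ol | C=C(C)[C@H](CC=C(C)C)CO | intermediate
6 | (2S)‑1‑iodo‑5‑methyl‑2‑(prop‑1‑en‑2‑yl)hex‑4‑ene | C=C(C)[C@H](CC=C(C)C)CI | intermediate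
7 | resorcinol | Oc1cccc(O)c1 | starting material
8 | 1,3‑bis(methoxymethoxy)benzene | COCOc1cccc(OCOC)c1 | intermediate
9 | 3,5‑bis(methoxymethoxy)phenol | COCOc1cc(O)cc(OCOC)c1 | intermediate
10 | 1,3,5‑tris(methoxymethoxy)benzene | COCOc1cc(OCOC)cc(OCOC)c1 | intermediate
11 | 2‑iodo‑1,3,5‑tris(methoxymethoxy)benzene | COCOc1cc(OCOC)c(I)c(OCOC)c1 | intermediate
12 | 2‑[(2R)‑lavandulyl]‑1,3,5‑tris(methoxymethoxy)benzene | C=C(C)[C@H](CC=C(C)C)Cc1c(OCOC)cc(OCOC)cc1OCOC | intermediate
13 | 3'‑lavandulyl‑2',4',6'‑tris(methoxymethoxy)acetophenone | C=C(C)[C@H](CC=C(C)C)Cc1c(OCOC)cc(OCOC)c(C(C)=O)c1OCOC | intermediate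
14 | 3'‑lavandulyl‑2',4',6'‑trihydroxyacetophenone | C=C(C)[C@H](CC=C(C)C)Cc1c(O)cc(O)c(C(C)=O)c1O | intermediate
15 | 2'‑hydroxy‑3'‑lavandulyl‑4',6'‑bis(methoxymethoxy)acetophenone | C=C(C)[C@H](CC=C(C)C)Cc1c(OCOC)cc(OCOC)c(C(C)=O)c1O | intermediate
16 | 2,4‑dihydroxybenzaldehyde | O=Cc1ccc(O)cc1O | intermediate
17 | 2,4‑bis(methoxymethoxy)benzaldehyde | COCOc1ccc(C=O)c(OCOC)c1 | intermediate
18 | (E)‑2'‑hydroxychalcone tetra‑MOM ether bearing the (2R)‑lavandulyl group | C=C(C)[C@H](CC=C(C)C)Cc1c(OCOC)cc(OCOC)c(C(=O)/C=C/c2ccc(OCOC)cc2OCOC)c1O | intermediate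
19 | (2S)‑tetra‑MOM‑sophoraflavanone G | C=C(C)[C@H](CC=C(C)C)Cc1c(OCOC)cc(OCOC)c2c1O[C@H](c1ccc(OCOC)cc1OCOC)CC2=O | intermediate
20 | sophoraflavanone G | C=C(C)[C@H](CC=C(C)C)Cc1c(O)cc(O)c2c1O[C@H](c1ccc(O)cc1O)CC2=O | target

## Totals
- Total step count: 17.
- Longest linear sequence: 11 (Steps 5→6→7→8→9→10→11→12→15→16→17). Steps 1–4 and 13–14 run in parallel.

## Three steps most likely to fail
1. **Step 9 (Negishi).** The aryl iodide is very hindered and electron‑rich, and the alkylzinc has a tertiary allylic β‑H, so β‑hydride elimination and racemisation are possible.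
   - Fallback (different approach): lithiate 10 and formylate it, then reduce and brominate to the benzyl bromide. Alkylate the Evans imide of 5‑methylhex‑4‑enoic acid with it. Build the isopropenyl group from the imide by Weinreb amide → MeMgBr → Petasis or Wittig methylenation. This joins at the same point in the route.
2. **Step 16 (asymmetric oxa‑Michael).** The 2,4‑dialkoxy B ring deactivates the enone, so the reaction is slow and the dr may be low. The flavanone is also base‑labile and can epimerise by retro‑Michael.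
   - Fallback (different approach): cyclise 18 unselectively (NaOAc, EtOH, reflux) and separate the (2S) diastereomer of 19 by preparative chiral HPLC. Alternatively, build the 8‑lavandulylchromone from 15 and add the 2,4‑bis(MOMO)phenylboronic acid by Pd‑catalysed asymmetric conjugate arylation.
3. **Step 12 (regioselective bis‑MOM protection).** If the 6'‑OH is left free instead of the 2'‑OH, ring closure gives the 6‑lavandulyl regioisomer.
   - Fallback (different approach): desymmetrise earlier. O‑allylate 9, then repeat the DoM/iodination/Negishi/acetylation sequence on that ether. Remove the MOM group ortho to both the ketone and the lavandulyl by chelation‑controlled MgBr2 cleavage, carry the allyl ether through to the end, and remove it with Pd(0)/PhSiH3.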